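## Analysis of the target

The target is a daucane-type sesquiterpenoid diester built on a trans-fused bicyclo[5.3.0]decane. The five-membered ring B (C1–C2–C3–C4–C5) carries a β methyl group on quaternary C1, an α angeloyloxy group on C2 and a tertiary carbinol at C4 (β OH, α isopropyl). The seven-membered ring A (C1–C5–C6–C7–C8–C9–C10) carries an α angeloyloxy group on C6, a methyl group on C8 and the C8=C9 double bond. This numbering is kept for the corresponding atoms of every intermediate. The five stereocentres form two contiguous groups that meet at the ring fusion, C1–C2 and C4–C5–C6, with H5 α and the C1 methyl β (trans fusion). The sensitive features are the two (Z)-2-methylbut-2-enoates, which isomerise readily to tiglates, the tertiary alcohol, which lies β to C6 and invites elimination or retro-aldol opening while C6 is a ketone, and the trisubstituted olefin, whose position cannot be corrected by equilibration. The difficulties are the quaternary centre beside an oxygenated carbon, the seven-membered ring, the trans fusion and the differentiation of three hydroxyls and two ring carbonyl positions. The strategy rests on two relations: C10 on C1 is cis to the C2 oxygen, and C6 and C9 are 1,5-related through the C5–C1 bond. A cyclopentane-1,3-dione enol ether hung on the C2 oxygen therefore holds its enone double bond (C6=C10) over a C1=C5 olefin of ring B, so that [2+2] photocycloaddition and cyclobutane cleavage grow ring A by two carbons and leave a C9 ketone as the handle for the olefin.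

## Retrosynthetic reasoning

**Ester bonds (27 ⇒ 24 + two equivalents of 25).** The two acyl C–O bonds at O2 and O6 are cut last in the analysis, so that they are formed last in the synthesis. Angelates do not survive strong base, hydride or palladium hydride chemistry without risk of Z→E isomerisation. Each of the two secondary hydroxyls of triol 24 takes one molecule of angelic acid 25, and the hindered tertiary C4 hydroxyl needs no protection during the acylation.

**Olefin from ketone (24 ⇒ 23 ⇒ 22 ⇒ 20 ⇒ 19).** The C8=C9 double bond is traced to enol triflate 22 and, through silyl enol ether 20, to a C9 ketone (19). The ketone sits exactly where a dione-derived ring expansion leaves it. The forward sequence has to enolise C9 toward C8 and not toward C10, and the hydroxyls are silylated for this stage.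

**C6 carbinol and ring fusion (19 ⇒ 18 ⇒ 17 ⇒ 16).** The C6–H bond is removed to give diketone 17. The C4 hydroxyl is β to C6 and can direct a hydride to one face of that carbonyl only, which also distinguishes C6 from C9. The C5 centre is adjustable while C6 is a ketone, so trans-fused 17 is traced to its cis-fused epimer 16.

**Key disconnection (16 ⇒ 15 ⇒ 14).** Reconnecting C6 to C10 (retro-aldol in reverse) and tying the C2 hydroxyl to C6 as an ether gives cage compound 15. Cutting its C5–C6 and C1–C10 bonds gives enol ether 14, in which ring A is absent. These two bonds are chosen because one creates the quaternary centre C1 and the other joins C5 to the future C6 carbonyl. The oxygen tether makes both bonds form on the α face, which is what C1 needs.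

**Enol ether and C8 methyl (14 ⇒ 12 ⇒ 8 + 10; 10 ⇒ 9).** The C8 methyl is removed first (12), because a kinetic enolate of the vinylogous ester places it unambiguously next to C9. The C6–O bond is then cut to trans diol 8 and chloro enone 10, made from the symmetrical dione 9. A basic substitution is used because the tertiary allylic alcohol of 8 would not tolerate acid-catalysed enol ether exchange, and the symmetrical partner avoids regioisomeric enol ethers.

**Ring B (8 ⇒ 7 ⇒ 6 ⇒ 5 ⇒ 3 + 4; 3 ⇒ 2 ⇒ 1).** The C2 carbinol of 8 comes from ketone 7 by reduction directed by the C4 hydroxyl. The tertiary carbinol comes from addition of the isopropyl reagent 4 to enone 3, anti to a silyloxy group on C2 that is later oxidised (6 ⇒ 7). Enone 3 is the β-methyl homologue of the single-enantiomer building block 1, reached by conjugate methylation to 2 and dehydrogenation. The stereochemical information of 1 is thus relayed to C4 and from there back to C2.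

## Alternatives that were turned down

**Alternative 1:** Acid A2 would be disconnected at C1–C10, with the C8–O bond re-formed, back to the seven-membered lactone A1 (ring oxygen on C8, which also carries the C8 methyl and the C9=C10 vinyl group). In the forward step LiN(i-Pr)2 and Me3SiCl would O-silylate the enolate of A1, and a [3,3] shift (Ireland–Claisen) would form C1–C10, break C8–O and leave the C8=C9 double bond inside the new carbocycle.
- For: the olefin is placed unambiguously by the pericyclic step, and the quaternary centre is made thermally with chirality transfer from C8. On olefin placement this is stronger than the chosen route, which has to control the direction of enolisation of a C9 ketone.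
- Against: C10 must arrive on the lactone face that already carries the bulky C5 side chain, and a boat-like transition state is required for a cis olefin in a seven-membered ring. A1 itself needs a fully substituted C8 of defined configuration. After the key step ring B is still open: C3 has to be inserted between the C2 carboxyl and the masked C4 ketone, the C4 carbinol has to be set in a ring closure of uncertain facial sense, and C2 has to be taken from acid to α alcohol.
- Comparison: the chosen strategy sets the ring B stereocentres first on a simple cyclopentene and grows ring A in one operation, so less uncontrolled chemistry follows the key step.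

**Alternative 2:** Diene A5 would be disconnected at C7–C8 and C9–C10 into the ring B-fused vinylcyclopropane A3 (cyclopropane C1–C5–C10, 1-siloxyvinyl group on C5) and the alkyne A4. In the forward step [Rh(CO)2Cl]2 (monovalent rhodium) would open the C5–C10 bond of A3, insert A4 and close ring A as a cycloheptadiene.
- For: it is convergent, catalytic and thermal. The C6 oxygen arrives as a silyl enol ether and the C8=C9 olefin as a vinylsilane, so on olefin position and on scalability it is as strong as or stronger than the chosen route.
- Against: the orientation of the unsymmetrical alkyne (methyl at C8, silicon at C9) is not secured. C5 becomes trigonal, so the ring fusion must again be set afterwards, with no gain over the chosen route on that point. The vinylsilane needs a protodesilylation beside acid-sensitive groups. A3, a fully substituted tris-silyloxy bicyclo[3.1.0]hexane with an α-face cyclopropane, needs a long synthesis of its own, and an intermolecular reaction of an internal alkyne with so hindered a substrate is doubtful.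
- Comparison: the chosen strategy obtains the same C6/C9 oxygenation pattern from a cheap dione in an intramolecular step whose regiochemistry is fixed by the tether.

**Alternative 3:** Diol A7 would be disconnected at C1–C5 and C4–O to the cis epoxide A6 of a (4E,8Z)-cyclodecadiene. In the forward step BF3·OEt2 in wet dichloromethane would open the epoxide at tertiary C1, the C4=C5 olefin would attack across the ring, and water would trap the C4 cation.
- For: both rings, all five stereocentres and the C8=C9 olefin are present after one step, and only desilylation and acylation remain. In step count after the key step and in olefin placement this is clearly stronger than the chosen route.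
- Against: four stereocentres depend on the conformation of a ten-membered ring with no local control element. Capture of the C4 cation by water on the β face must outrun proton loss and hydride shifts. A6 requires a ten-membered ring with two trisubstituted olefins (4E,8Z), a C6 stereocentre and an epoxidation that selects C1=C2 among three trisubstituted double bonds.
- Comparison: the chosen strategy is longer after the key step, but every stereocentre is set by an identifiable neighbouring group, and ring strain drives the key step instead of opposing it.

Key step: step 10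

## Route

Remark: (R)-4-(tert-butyldimethylsilyloxy)cyclopent-2-en-1-one (1) is taken as a purchasable single enantiomer.

Remark: the methyl-bearing C8 of 14–19 is formed without control; both epimers are carried together and one is drawn, since C8 becomes trigonal in step 14.

Step 1
Reactants: 1 (R)-4-(tert-butyldimethylsilyloxy)cyclopent-2-en-1-one
Product: 2 (3R,4R)-4-(tert-butyldimethylsilyloxy)-3-methyl-1-(trimethylsilyloxy)cyclopent-1-ene (methyl trans to the silyloxy group)
Conditions: Me2CuLi (from MeLi, CuI), TMSCl, Et2O/THF, −78 °C
Reagents that add atoms: lithium dimethylcuprate, [Li+].C[Cu-]C; chlorotrimethylsilane, C[Si](C)(C)Cl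
Why: Cuprate conjugate addition, accelerated and trapped by the silyl chloride, occurs anti to the silyloxy group; the new methyl-bearing centre is removed again in step 2, so only the position of the enol ether matters.

Step 2
Reactants: 2 (3R,4R)-4-(tert-butyldimethylsilyloxy)-3-methyl-1-(trimethylsilyloxy)cyclopent-1-ene
Product: 3 (R)-4-(tert-butyldimethylsilyloxy)-3-methylcyclopent-2-en-1-one
Conditions: Pd(OAc)2 (10 mol %), O2 (1 atm), DMSO, 25 °C
Reagents that add atoms: none
Why: Saegusa–Ito oxidation; the palladium enolate can undergo β-hydride elimination only toward C1, which returns the enone with the methyl group on its β-carbon, and the C2 stereocentre is not touched.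

Step 3
Reactants: 3 (R)-4-(tert-butyldimethylsilyloxy)-3-methylcyclopent-2-en-1-one; 4 isopropylmagnesium chloride
Product: 5 (1R,4R)-4-(tert-butyldimethylsilyloxy)-3-methyl-1-(propan-2-yl)cyclopent-2-en-1-ol (isopropyl α; both oxygens β)
Conditions: 4, CeCl3, THF, −78 °C; aq NH4Cl
Reagents that add atoms: none
Why: The organocerium reagent adds 1,2 to the enone without enolisation or reduction and attacks C4 anti to the β silyloxy group on C2, so the isopropyl group becomes α and the new hydroxyl β as in the target. The minor C4 epimer is removed by chromatography here, because after step 5 it would be the enantiomer of 7.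

Step 4
Reactants: 5 (1R,4R)-4-(tert-butyldimethylsilyloxy)-3-methyl-1-(propan-2-yl)cyclopent-2-en-1-ol
Product: 6 (1R,4R)-3-methyl-1-(propan-2-yl)cyclopent-2-ene-1,4-diol (cis diol)
Conditions: TBAF, THF, 0 °C → rt
Reagents that add atoms: none
Why: Fluoride cleaves the silyl ether; the non-acidic conditions spare the tertiary allylic alcohol.

Step 5
Reactants: 6 (1R,4R)-3-methyl-1-(propan-2-yl)cyclopent-2-ene-1,4-diol
Product: 7 (R)-4-hydroxy-2-methyl-4-(propan-2-yl)cyclopent-2-en-1-one
Conditions: MnO2, CH2Cl2, rt
Reagents that add atoms: none
Why: MnO2 oxidises only the secondary allylic alcohol; the tertiary carbinol at C4 now holds all the stereochemical information.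

Step 6
Reactants: 7 (R)-4-hydroxy-2-methyl-4-(propan-2-yl)cyclopent-2-en-1-one
Product: 8 (1R,4S)-3-methyl-1-(propan-2-yl)cyclopent-2-ene-1,4-diol (trans diol; C2–OH α and C4–OH β)
Conditions: Me4NBH(OAc)3, MeCN/AcOH, −25 °C
Reagents that add atoms: none
Why: Evans–Saksena reduction; the C4 hydroxyl binds the borohydride and delivers hydride to the β face of the C2 carbonyl, so the new hydroxyl is α and trans to the C4 hydroxyl. Attack anti to the α isopropyl group points the same way, and the mild reagent does not reduce the conjugated double bond.

Step 7
Reactants: 9 cyclopentane-1,3-dione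
Product: 10 3-chlorocyclopent-2-en-1-one
Conditions: (COCl)2, DMF (cat.), CH2Cl2, 0 °C → rt
Reagents that add atoms: oxalyl chloride, O=C(Cl)C(=O)Cl
Why: Vinylogous acid chloride formation from the enol form of the dione; the symmetrical dione cannot give regioisomers.

Step 8
Reactants: 8 (1R,4S)-3-methyl-1-(propan-2-yl)cyclopent-2-ene-1,4-diol; 10 3-chlorocyclopent-2-en-1-one
Product: 12 3-{[(1S,4R)-4-hydroxy-2-methyl-4-(propan-2-yl)cyclopent-2-en-1-yl]oxy}cyclopent-2-en-1-one, via sodium alkoxide 11 (not isolated)
Conditions: NaH (1.0 equiv), THF, 0 °C; then 10, 0 °C → rt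
Reagents that add atoms: none
Why: Addition–elimination (vinylic substitution) of the secondary alkoxide on the β-chloro enone gives the vinylogous ester under basic conditions, which the acid-labile tertiary allylic alcohol tolerates. The hindered tertiary alkoxide does not compete, and C2 keeps its configuration because its C–O bond is not broken.

Step 9
Reactants: 12 3-{[(1S,4R)-4-hydroxy-2-methyl-4-(propan-2-yl)cyclopent-2-en-1-yl]oxy}cyclopent-2-en-1-one
Product: 14 3-{[(1S,4R)-4-hydroxy-2-methyl-4-(propan-2-yl)cyclopent-2-en-1-yl]oxy}-5-methylcyclopent-2-en-1-one (C8 epimers; one drawn), via dilithium alkoxide enolate 13 (not isolated)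
Conditions: LDA (2.2 equiv), THF, −78 °C; MeI, −78 → −40 °C
Reagents that add atoms: iodomethane, CI
Why: Stork–Danheiser alkylation; kinetic deprotonation of a β-alkoxy enone occurs at the α′ position, so the methyl group enters at C8 beside the C9 carbonyl and not beside C6. The tertiary lithium alkoxide is inert to iodomethane at low temperature.

Step 10
Reactants: 14 3-{[(1S,4R)-4-hydroxy-2-methyl-4-(propan-2-yl)cyclopent-2-en-1-yl]oxy}-5-methylcyclopent-2-en-1-one
Product: 16 cis-fused 2α,4β-dihydroxy-6,9-diketone (H5 β; C1 methyl β; C4 isopropyl α; C8 methyl), via photoadduct 15 (not isolated)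
Conditions: hν (medium-pressure Hg lamp, Pyrex, λ > 290 nm), degassed MeCN, 0 °C; then 2 M aq HCl, THF, 0 °C → rt
Reagents that add atoms: water, O
Why: The excited vinylogous ester attacks the tethered ring B olefin by the rule of five: its β-carbon C6 bonds to the distal olefin carbon C5 and closes a five-membered ring through the ether oxygen and C2, and the α-keto radical at C10 then recombines with the tertiary radical at C1 to close the four-membered ring, giving the crossed 2-oxabicyclo[2.1.1]hexane 15 and not the straight adduct, which would contain an oxetane. The closest known reaction type is the crossed intramolecular enone–olefin [2+2] photocycloaddition of β-(alkenyloxy) enones followed by a de Mayo-type retro-aldol cleavage. In acid the C9 carbonyl is protonated, a lone pair of the tether oxygen lying anti to the strained C6–C10 bond pushes that bond open, and hydration of the oxocarbenium ion with collapse of the hemiketal frees the C6 ketone and the C2 hydroxyl. Ring A is therefore closed by fragmentation of the cyclobutane fused to the five-membered ketone, a two-carbon ring growth, and not by a direct seven-membered closure. The stereocentre that counts is C1: the two-atom tether from the α oxygen on C2 can deliver C10 only to the α face, cis to that oxygen as in the target. C5 is formed cis (C6 α) for the same reason and is corrected in step 11, while C6 and C10 of 15 are fixed by the cage and disappear on cleavage. The step needs crossed regiochemistry and α-face selectivity, both imposed by the tether length, at the price that C6 must bond beside the α isopropyl group on C4.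

Step 11
Reactants: 16 cis-fused 2α,4β-dihydroxy-6,9-diketone
Product: 17 trans-fused 2α,4β-dihydroxy-6,9-diketone (H5 α)
Conditions: DBU (0.3 equiv), PhMe, 25 °C
Reagents that add atoms: none
Why: Epimerisation through the C5–C6 enol(ate); in the cis isomer C6 is crowded against the α isopropyl group on C4, whereas in the trans isomer it lies beside the smaller β hydroxyl, to which the C6 carbonyl can hydrogen-bond, so equilibrium should favour 17. A catalytic amidine base in an aprotic solvent keeps retro-aldol opening and dehydration at C4 to a minimum.

Step 12
Reactants: 17 trans-fused 2α,4β-dihydroxy-6,9-diketone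
Product: 18 trans-fused 2α,4β,6α-trihydroxy-9-ketone
Conditions: Me4NBH(OAc)3 (1.5 equiv), MeCN/AcOH, −30 °C
Reagents that add atoms: none
Why: Evans–Saksena reduction; only the C6 ketone is β to a hydroxyl (C4–OH) and cis to it, so hydride is delivered intramolecularly to the β face of C6 and the new hydroxyl is α. The C9 ketone has no such partner, and a small excess of reagent keeps hydride from being relayed to it.

Step 13
Reactants: 18 trans-fused 2α,4β,6α-trihydroxy-9-ketone
Product: 19 2α,6α-bis(triethylsilyloxy)-4β-hydroxy-9-ketone
Conditions: TESCl, imidazole, DMAP (cat.), DMF, 0 °C → rt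
Reagents that add atoms: chlorotriethylsilane, CC[Si](CC)(CC)Cl
Why: Silylation of the two secondary hydroxyls; the hindered tertiary hydroxyl does not react with the silyl chloride, and trapping of the open form removes any transannular hemiketal between O6 and C9.

Step 14
Reactants: 19 2α,6α-bis(triethylsilyloxy)-4β-hydroxy-9-ketone
Product: 20 C8=C9 trimethylsilyl enol ether with 2α,6α-bis(triethylsilyloxy) and 4β-(trimethylsilyloxy) groups
Conditions: TMSCl, NaI, Et3N, MeCN, rt → 40 °C
Reagents that add atoms: chlorotrimethylsilane, C[Si](C)(C)Cl
Why: Iodotrimethylsilane made in situ with triethylamine forms silyl enol ethers under equilibrating conditions, which should favour the more substituted C8=C9 isomer over the C9=C10 isomer beside quaternary C1. The tertiary hydroxyl is silylated in the same operation and so protected for steps 15 and 16.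

Step 15
Reactants: 20 C8=C9 trimethylsilyl enol ether
Product: 22 C8=C9 enol triflate (C9–OTf) with 2α,6α-bis(triethylsilyloxy) and 4β-(trimethylsilyloxy) groups, via lithium enolate 21 (not isolated)
Conditions: MeLi (1.05 equiv), THF, 0 °C; then PhNTf2, −78 → 0 °C
Reagents that add atoms: N-phenylbis(trifluoromethanesulfonimide), O=S(=O)(N(c1ccccc1)S(=O)(=O)C(F)(F)F)C(F)(F)F
Why: Methyllithium cleaves the enol silyl ether to the regiodefined lithium enolate, which is O-triflated without equilibration; alkyl silyl ethers are not attacked under these conditions.

Step 16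
Reactants: 22 C8=C9 enol triflate
Product: 23 2α,6α-bis(triethylsilyloxy)-4β-(trimethylsilyloxy) C8=C9 olefin
Conditions: Pd(OAc)2 (5 mol %), PPh3, Bu3N, HCO2H, DMF, 60 °C
Reagents that add atoms: none
Why: Palladium-catalysed reduction of the enol triflate with formate as hydride source (oxidative addition, formate exchange, decarboxylation, reductive elimination) replaces the triflate by hydrogen and leaves the double bond fixed between C8 and C9.

Step 17
Reactants: 23 2α,6α-bis(triethylsilyloxy)-4β-(trimethylsilyloxy) C8=C9 olefin
Product: 24 2α,4β,6α-triol with the C8=C9 double bond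
Conditions: HF·pyridine, pyridine, THF, 0 °C → rt
Reagents that add atoms: none
Why: Fluoride-mediated cleavage of the two triethylsilyl ethers and the tertiary trimethylsilyl ether; the buffered reagent should not isomerise the trisubstituted olefin.

Step 18
Reactants: 24 2α,4β,6α-triol with the C8=C9 double bond; 25 angelic acid
Product: 27 target 2α,6α-bis(angeloyloxy)-4β-hydroxy C8=C9 olefin (CNP0303897.1), via angelic 2,4,6-trichlorobenzoic anhydride 26 (not isolated)
Conditions: 25 (3 equiv), 2,4,6-Cl3C6H2COCl (3 equiv), Et3N, PhMe, rt; then 24, 80 °C
Reagents that add atoms: angelic acid (the second equivalent of 25 that enters the product), C/C=C(/C)C(=O)O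
Why: Yamaguchi-type esterification through the mixed anhydride acylates hindered secondary alcohols without a nucleophilic amine catalyst that could add to the enoate, so the Z geometry should be kept. The hydroxyls on C2 and C6 each take one angeloyl group from 26, so two equivalents of 25 end up in the product and a third is used as excess. The tertiary C4 hydroxyl is too hindered to react.

## Compound list

1 | (R)-4-(tert-butyldimethylsilyloxy)cyclopent-2-en-1-one | O=C1C=C[C@H](O[Si](C)(C)C(C)(C)C)C1 | starting material
2 | (3R,4R)-4-(tert-butyldimethylsilyloxy)-3-methyl-1-(trimethylsilyloxy)cyclopent-1-ene | C[Si](C)(C)OC1=C[C@@H](C)[C@H](O[Si](C)(C)C(C)(C)C)C1 | intermediate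
3 | (R)-4-(tert-butyldimethylsilyloxy)-3-methylcyclopent-2-en-1-one | O=C1C=C(C)[C@H](O[Si](C)(C)C(C)(C)C)C1 | intermediate
4 | isopropylmagnesium chloride | CC(C)[Mg]Cl | starting material
5 | (1R,4R)-4-(tert-butyldimethylsilyloxy)-3-methyl-1-(propan-2-yl)cyclopent-2-en-1-ol | CC1=C[C@](O)(C(C)C)C[C@H]1O[Si](C)(C)C(C)(C)C | intermediate
6 | (1R,4R)-3-methyl-1-(propan-2-yl)cyclopent-2-ene-1,4-diol (cis diol) | CC1=C[C@](O)(C(C)C)C[C@H]1O | intermediate
7 | (R)-4-hydroxy-2-methyl-4-(propan-2-yl)cyclopent-2-en-1-one | CC1=C[C@](O)(C(C)C)CC1=O | intermediate
8 | (1R,4S)-3-methyl-1-(propan-2-yl)cyclopent-2-ene-1,4-diol (trans diol) | CC1=C[C@](O)(C(C)C)C[C@@H]1O | intermediate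
9 | cyclopentane-1,3-dione | O=C1CCC(=O)C1 | starting material
10 | 3-chlorocyclopent-2-en-1-one | O=C1CCC(Cl)=C1 | intermediate
11 | sodium (1S,4R)-4-hydroxy-2-methyl-4-(propan-2-yl)cyclopent-2-en-1-olate | CC1=C[C@](O)(C(C)C)C[C@@H]1[O-].[Na+] | intermediate (not isolated)
12 | 3-{[(1S,4R)-4-hydroxy-2-methyl-4-(propan-2-yl)cyclopent-2-en-1-yl]oxy}cyclopent-2-en-1-one | CC1=C[C@](O)(C(C)C)C[C@@H]1OC2=CC(=O)CC2 | intermediate
13 | dilithium alkoxide enolate of 12 (tertiary alkoxide and cross-conjugated α′ enolate) | CC1=C[C@]([O-])(C(C)C)C[C@@H]1OC2=CC([O-])=CC2.[Li+].[Li+] | intermediate (not isolated)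
14 | 3-{[(1S,4R)-4-hydroxy-2-methyl-4-(propan-2-yl)cyclopent-2-en-1-yl]oxy}-5-methylcyclopent-2-en-1-one (C8 epimers, one drawn) | CC1=C[C@](O)(C(C)C)C[C@@H]1OC2=CC(=O)[C@@H](C)C2 | intermediate
15 | crossed photoadduct: 2-oxabicyclo[2.1.1]hexane with the ether oxygen bridging C2 and C6, cyclobutane C1–C5–C6–C10 on the α face, C9 ketone | C[C@]12[C@@H]3C[C@@](O)(C(C)C)[C@H]1[C@]4(O3)C[C@H](C)C(=O)[C@H]24 | intermediate (not isolated)
16 | cis-fused 2α,4β-dihydroxy-1β,8-dimethyl-4α-isopropylbicyclo[5.3.0]decane-6,9-dione (skeleton numbering, H5 β) | O=C1C[C@H](C)C(=O)C[C@@]2(C)[C@@H](O)C[C@@](O)(C(C)C)[C@@H]12 | intermediate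
17 | trans-fused epimer of 16 (H5 α) | O=C1C[C@H](C)C(=O)C[C@@]2(C)[C@@H](O)C[C@@](O)(C(C)C)[C@H]12 | intermediate
18 | trans-fused 2α,4β,6α-trihydroxy-9-ketone | O[C@H]1C[C@H](C)C(=O)C[C@@]2(C)[C@@H](O)C[C@@](O)(C(C)C)[C@H]12 | intermediate
19 | 2α,6α-bis(triethylsilyl) ether of 18 | CC[Si](CC)(CC)O[C@H]1C[C@H](C)C(=O)C[C@@]2(C)[C@@H](O[Si](CC)(CC)CC)C[C@@](O)(C(C)C)[C@H]12 | intermediate
20 | C8=C9 trimethylsilyl enol ether of 19 with the C4 hydroxyl as trimethylsilyl ether | CC[Si](CC)(CC)O[C@H]1CC(C)=C(O[Si](C)(C)C)C[C@@]2(C)[C@@H](O[Si](CC)(CC)CC)C[C@@](O[Si](C)(C)C)(C(C)C)[C@H]12 | intermediate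
21 | lithium C8=C9 enolate | CC[Si](CC)(CC)O[C@H]1CC(C)=C([O-])C[C@@]2(C)[C@@H](O[Si](CC)(CC)CC)C[C@@](O[Si](C)(C)C)(C(C)C)[C@H]12.[Li+] | intermediate (not isolated)
22 | C8=C9 enol triflate | CC[Si](CC)(CC)O[C@H]1CC(C)=C(OS(=O)(=O)C(F)(F)F)C[C@@]2(C)[C@@H](O[Si](CC)(CC)CC)C[C@@](O[Si](C)(C)C)(C(C)C)[C@H]12 | intermediate
23 | 2α,6α-bis(triethylsilyloxy)-4β-(trimethylsilyloxy) C8=C9 olefin | CC[Si](CC)(CC)O[C@H]1CC(C)=CC[C@@]2(C)[C@@H](O[Si](CC)(CC)CC)C[C@@](O[Si](C)(C)C)(C(C)C)[C@H]12 | intermediate
24 | 2α,4β,6α-triol with the C8=C9 double bond | O[C@H]1CC(C)=CC[C@@]2(C)[C@@H](O)C[C@@](O)(C(C)C)[C@H]12 | intermediate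
25 | angelic acid, (Z)-2-methylbut-2-enoic acid | C/C=C(/C)C(=O)O | starting material
26 | angelic 2,4,6-trichlorobenzoic anhydride | C/C=C(/C)C(=O)OC(=O)c1c(Cl)cc(Cl)cc1Cl | intermediate (not isolated)
27 | CNP0303897.1, 2α,6α-bis(angeloyloxy)-4β-hydroxy C8=C9 olefin | C/C=C(/C)C(=O)O[C@H]1CC(C)=CC[C@@]2(C)[C@@H](OC(=O)/C(C)=C\C)C[C@@](O)(C(C)C)[C@H]12 | target

## Step count and risks

Total step count: 18. Longest linear sequence: 17 steps (steps 1–6 and 8–18, from 1 to 27); step 7 is a one-step side branch.

**Step 10 (key step).**
- What may go wrong: closure of the biradical may be inefficient because C6 must bond on the α face beside the isopropyl group, so reversion and hydrogen transfer can compete. In the acid stage, ionisation of the tertiary C4 alcohol or cationic rearrangement of the strained cage may outrun heterolysis of C6–C10, or the cage may not open at all if the tether oxygen is a poor donor.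
- Fallback: the acid-induced opening is replaced by a base-induced elimination–addition sequence that needs no oxocarbenium ion. It sets out from 15. DBU in THF should expel the C2 alkoxide from the C9 enolate (retro-oxa-Michael) to give the cyclobutene enone F1 with the C2 hydroxyl free. Aqueous LiOH then adds hydroxide to C6 of the strained enone, the resulting cyclobutanol undergoes the classical de Mayo retro-aldol, and C5 equilibrates in the same medium, so the route is rejoined at 17.

**Step 11.**
- What may go wrong: retro-aldol opening of ring B at C4–C5 (which would scramble C4) or E1cB loss of the C4 hydroxyl may compete with epimerisation, and the cis isomer may be held back as a hemiketal between O2 and C6.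
- Fallback: it sets out from 16. Both hydroxyls are masked (TMSOTf, 2,6-lutidine) to give the bis(trimethylsilyl) ether F2, which can undergo neither retro-aldol nor hemiketal formation. DBU equilibration then gives the trans-fused bis(trimethylsilyl) ether F3, and HF·pyridine returns 17.

**Step 14 (with step 15).**
- What may go wrong: incomplete regiocontrol in the enolisation of the C9 ketone would carry some C9=C10 enol ether forward to a C9=C10 olefin, which cannot be corrected later because isomerisation would also populate C7=C8.
- Fallback: the regiochemistry is made a matter of structure. It sets out from 19. Dehydrogenation with IBX (DMSO, 70 °C) can occur only between C7 and C8, because C10 is attached to quaternary C1, and gives the C7=C8 enone F4. Condensation with tosylhydrazide gives the tosylhydrazone F5. Catecholborane reduction followed by NaOAc-induced loss of sulfinate and dinitrogen moves the double bond from C7=C8 to C8=C9, with hydrogen delivered to C7, and gives the bis(triethylsilyl) ether F6. HF·pyridine converts F6 to 24, where the route is rejoined.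

**Step 18.**
- What may go wrong: isomerisation of the angeloyl group to the tigloyl group during activation, or incomplete acylation of the hindered C2 hydroxyl beside quaternary C1, which would leave a monoester.
- Fallback: the Z olefin is built after esterification. It sets out from 24. DCC/DMAP coupling with 2-[bis(2,2,2-trifluoroethoxy)phosphoryl]propanoic acid gives the bis(phosphonopropionate) F7, and Still–Gennari olefination (KHMDS, 18-crown-6, acetaldehyde, THF, −78 °C) forms both Z-configured 2-methylbut-2-enoates and so arrives at 27.

**Step 3.**
- What may go wrong: modest facial selectivity in the organocerium addition. Any C4 epimer left in 5 becomes the enantiomer of 7 after step 5 and lowers the enantiomeric purity.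
- Fallback: the ketone stage is avoided. It sets out from 6. Mitsunobu etherification (PPh3, DIAD) with dione 9 inverts C2 and installs the vinylogous ester in one operation, arriving directly at 12. The minor C4 epimer then stays a diastereomer and can be removed at any later stage. No new compound is made (entry F0).

## Further compounds

F1 | step 10 | cyclobutene enone (C6=C10) with free 2α and 4β hydroxyls | C[C@]12[C@@H](O)C[C@@](O)(C(C)C)[C@H]1C3=C2C(=O)[C@@H](C)C3
F2 | step 11 | cis-fused 2α,4β-bis(trimethylsilyloxy)-6,9-diketone | O=C1C[C@H](C)C(=O)C[C@@]2(C)[C@@H](O[Si](C)(C)C)C[C@@](O[Si](C)(C)C)(C(C)C)[C@@H]12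
F3 | step 11 | trans-fused 2α,4β-bis(trimethylsilyloxy)-6,9-diketone | O=C1C[C@H](C)C(=O)C[C@@]2(C)[C@@H](O[Si](C)(C)C)C[C@@](O[Si](C)(C)C)(C(C)C)[C@H]12
F4 | step 14 | C7=C8 enone: 2α,6α-bis(triethylsilyloxy)-4β-hydroxy-9-ketone | CC[Si](CC)(CC)O[C@H]1C=C(C)C(=O)C[C@@]2(C)[C@@H](O[Si](CC)(CC)CC)C[C@@](O)(C(C)C)[C@H]12
F5 | step 14 | tosylhydrazone of F4 | CC[Si](CC)(CC)O[C@H]1C=C(C)C(=NNS(=O)(=O)c3ccc(C)cc3)C[C@@]2(C)[C@@H](O[Si](CC)(CC)CC)C[C@@](O)(C(C)C)[C@H]12
F6 | step 14 | 2α,6α-bis(triethylsilyloxy)-4β-hydroxy C8=C9 olefin | CC[Si](CC)(CC)O[C@H]1CC(C)=CC[C@@]2(C)[C@@H](O[Si](CC)(CC)CC)C[C@@](O)(C(C)C)[C@H]12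
F7 | step 18 | 2α,6α-bis{2-[bis(2,2,2-trifluoroethoxy)phosphoryl]propanoate} of 24 | CC(C(=O)O[C@H]1CC(C)=CC[C@@]2(C)[C@@H](OC(=O)C(C)P(=O)(OCC(F)(F)F)OCC(F)(F)F)C[C@@](O)(C(C)C)[C@H]12)P(=O)(OCC(F)(F)F)OCC(F)(F)F
F0 | step 3 | none | none
A1 | alternative 1 | seven-membered lactone: C2 carbonyl, ring oxygen on C8, C8 methyl and vinyl, C6 silyl ether, C5 bearing the 2-isopropyl-1,3-dioxolan-2-yl group, C1 methyl (either epimer) | CC1C(=O)O[C@@](C)(C=C)C[C@H](O[Si](C)(C)C(C)(C)C)[C@H]1C2(C(C)C)OCCO2
A2 | alternative 1 | ring A cycloheptene carboxylic acid with the C2 carboxyl on quaternary C1 | CC(C)(C)[Si](C)(C)O[C@H]1CC(C)=CC[C@@](C)(C(=O)O)[C@@H]1C2(C(C)C)OCCO2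
A3 | alternative 2 | ring B-fused vinylcyclopropane (cyclopropane C1–C5–C10 on the α face, 1-siloxyvinyl on C5) | C=C(O[Si](C)(C)C(C)(C)C)[C@]12C[C@@]1(C)[C@@H](O[Si](C)(C)C(C)(C)C)C[C@@]2(O[Si](C)(C)C(C)(C)C)C(C)C
A4 | alternative 2 | 1-(trimethylsilyl)propyne | CC#C[Si](C)(C)C
A5 | alternative 2 | bicyclic diene with C5=C6 silyl enol ether and C8=C9 vinylsilane | C[Si](C)(C)C1=C(C)CC(O[Si](C)(C)C(C)(C)C)=C2[C@@](C)(C1)[C@@H](O[Si](C)(C)C(C)(C)C)C[C@@]2(O[Si](C)(C)C(C)(C)C)C(C)C
A6 | alternative 3 | cis C1–C2 epoxide of the (4E,8Z)-cyclodeca-4,8-diene with C6 silyl ether | C[C@]12O[C@H]1C/C(C(C)C)=C\[C@@H](O[Si](C)(C)C(C)(C)C)C/C(C)=C\C2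
A7 | alternative 3 | bicyclic 2α,4β-diol with the C6 silyl ether | CC(C)(C)[Si](C)(C)O[C@H]1CC(C)=CC[C@@]2(C)[C@@H](O)C[C@@](O)(C(C)C)[C@H]12
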